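## Structural features

The target 19 is a 2,3-trans-dihydroflavonol. Benzo ring A (C4a to C8a) is fused to the dihydropyranone ring C (O1, C2, C3, C4), and aryl ring B sits on C2. C2 and C3 are neighbouring stereocentres, both R, with ring B and the C3 hydroxyl trans. C2 is a benzylic ether carbon para to the 4'-methoxy group, and C3 is the carbinol carbon of an α-hydroxy ketone. Ring A has the phloroglucinol oxygen pattern (O1, O5, O7) with one prenyl group (3-methylbut-2-en-1-yl) on C8; ring B carries a second prenyl group on C3', next to the methoxy group. The fragile groups are: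
- the two trisubstituted alkenes, which rule out protic acid, electrophilic oxidants and hydrogenation (the C8 prenyl group can also close onto O7);
- the p-methoxybenzylic C2–O1 bond, which ionises in acid and opens by elimination in base;
- the α-ketol and the free phenols, which are sensitive to base and air.

The difficulty is threefold: placing the prenyl group on C8 and not C6 (which means telling three phloroglucinol oxygens apart), setting the absolute trans-2,3 diad while two more electron-rich alkenes are present, and closing ring C without disturbing any of this. The key step exploits the fact that, once ring A is bound through O1, C4a is the only unsubstituted carbon ortho to O1. It is activated by O1 and O5 (ortho) and O7 (para), so an acyl carbon C4 held on the chain O1–C2–C3 has only one carbon to attack.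

## Logic of the disconnections

**19 to 18.** The three O–Si bonds at O3, O5 and O7 are cut last. Silicon is chosen because buffered fluoride is the one deprotection that is neutral towards two prenyl groups, an α-ketol and a benzylic ether together. The gain is that phenols and ketol stay masked through every earlier step. The demand is one reagent that cleaves two aryl silyl ethers and one secondary alkyl silyl ether without basic or strongly acidic conditions.

**18 to 16 (through 17).** The C4–C4a bond is cut, which opens ring C and turns the ketone into a carboxylic acid on the chain O1–C2–C3. The cut is made here because ring A of 16 offers exactly one nucleophilic carbon within reach of the acyl group. The gain is an acyclic diaryl-ether acid whose two stereocentres can be set by open-chain methods. The demand is an acylation mild enough for the alkenes, the benzylic ether and the α-oxygenated acyl group, and oxygen protecting groups that keep ring A electron-rich.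

**16 to 14 to 13 to 12.** No skeletal bond is cut. The carboxyl carbon is traced back to the primary hydroxyl of a 1,2-diol, because a diol is what an epoxide opening delivers. The demand is to tell the primary from the secondary hydroxyl (double silylation, then selective release of the primary one) and to oxidise without base, since the aldehyde stage carries a β-aryloxy leaving group.

**12 to 8 and 11.** The benzylic C–O bond (C2–O1 of 19) is cut. This is the most convergent cut: it separates ring A from ring B with its three-carbon chain, and an epoxide at that carbon supplies the electrophile and the neighbouring oxygen with fixed relative configuration. The demand is attack at the benzylic carbon with clean inversion, O- and not C-alkylation of 11, and aryl silyl ethers that survive a phenoxide. For that reason ring A carries triisopropylsilyl groups.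

**8 to 7 to 6 to 4 and 5.** The two oxirane C–O bonds are cut, then the ester is traced back and the C=C bond is cut. An allylic alcohol is chosen because it is the alkene type that can be epoxidised enantioselectively while a more electron-rich prenyl alkene is left alone. The demand is pure E geometry in 6 and 7 and catalyst control of the face in 8.

**4 to 3 to 1 and 2.** The O–CH3 bond and the aryl C3'–CH2 bond are cut. The para formyl group leaves only the position ortho to the hydroxyl open for C-alkylation. The demand is C- over O-alkylation of an ambident phenoxide.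

**11 to 10 to 9 and 2.** Two O–Si bonds and the aryl C–CH2 bond are cut. All ring carbons of 9 are equivalent, so only one monoprenyl compound can form, and in 10 the two hydroxyls next to the prenyl group are equivalent. The demand is to stop the silylation at the stage where one of these two hydroxyls is still free.

## Other disconnections considered

**Alternative 1:** The cut is C3–C4. The precursor would be the racemic aldehyde A1, a 2-aryl-2-aryloxyacetaldehyde whose ring A carries a triethylsilyl ketone at C4a and methoxymethyl ethers at O5 and O7. A catalytic chiral lithium phosphite of the TADDOL type would add to the acylsilane, silicon would shift from carbon to oxygen, and the resulting acyl anion equivalent would add to the aldehyde. A second silyl transfer with loss of the phosphite would give the 3-O-triethylsilyl flavanone A2.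
- In its favour: ring C, the C3–C4 bond and both stereocentres would arise in one catalytic step from a racemic substrate, and the O3 protecting group is delivered by the mechanism. On stereochemical economy this is better than the chosen plan, which uses steps 5 and 8 for the same diad.
- Against it: the acylsilane of A1 is flanked by two ortho oxygen substituents, which hinders phosphite addition. The aldehyde is α-aryl and α-aryloxy; the easy enolisation that allows the dynamic resolution also makes it hard to handle. The catalyst would have to select the aldehyde enantiomer and the face in an intramolecular closure, whereas the metallophosphite silyl benzoin is established for intermolecular cases. The methoxymethyl ethers of A2 need acid for removal, next to the C8 prenyl group.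
- Comparison: both plans fix the C8 prenyl group before ring closure, so they are equal on ring A regiochemistry. Mechanistically the alternative is an umpolung addition and the chosen plan an electrophilic substitution with two separately precedented stereochemical operations. In step count the alternative could be shorter before the ring closure but needs two different deprotections after it.

**Alternative 2:** The cut is O1–C8a. The precursor would be the open-chain aryl bromide A3, with bromine at C8a, silyl ethers at O3 and O4 and a free hydroxyl at the future C2. Under CuI (monovalent copper), 3,4,7,8-tetramethyl-1,10-phenanthroline and Cs2CO3 it would undergo intramolecular Ullmann-type etherification to the flavan-3,4-diol bis-silyl ether A4.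
- In its favour: the C2–O bond is never made by substitution at the p-methoxybenzylic carbon. The alkoxide is the nucleophile and the stereocentre is a spectator, so no inversion at an ionisable centre is needed. On this point it is better than the chosen plan, whose step 8 depends on exactly that inversion. No acid is involved.
- Against it: the bromide sits between the prenyl group and the side chain on a very electron-rich ring, which slows oxidative addition. Hot Cs2CO3 with a β-silyloxy alkoxide invites silyl migration from O3 to O2, which would divert the closure to a five-membered ring. A4 is at the oxidation level of a 3,4-diol, so O4 must be released selectively and oxidised, and the methoxymethyl ethers then need acid. Three contiguous stereocentres must be built, one of which is destroyed.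
- Comparison: both plans form one bond and close ring C on a fully substituted ring A, so they are equal there. After its key step the alternative needs at least three operations where the chosen plan needs one.

**Alternative 3:** The cut is C4a–C5, and with it ring A is made from a chain. The precursor would be the dihydropyranone keto ester A5, a (2R,3R)-2-aryl-3-silyloxy-2,3-dihydropyran-4-one carrying a prenyl-branched β-keto ester chain. With Mg(OCH3)2, deprotonation at the future C8 would give a dienolate that attacks the ester carbonyl through C4a; loss of methanol and enolisation would aromatise ring A to A6.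
- In its favour: the prenyl position and the two free hydroxyls of ring A follow from the chain. Neither the regiochemistry of a phloroglucinol C-alkylation nor the differentiation of three hydroxyls arises, which is better than steps 6 and 7 of the chosen plan. A6 needs only one silyl ether removed, so the endgame is equal in length.
- Against it: A5 must carry the C2/C3 diad on a ring in which O1 is β to the C4 carbonyl, so the basic magnesium alkoxide could open the ring by elimination or epimerise C3. Assembling the diketo ester with its prenyl branch needs several further C–C bond formations.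
- Comparison: the alternative builds the arene where the chosen plan substitutes an existing one, and it is the more elegant answer to ring A regiochemistry. The chosen plan is shorter overall and keeps its stereocentres away from enolate chemistry.

Key step: step 12

Remark on the chemistry: the two ring A oxygens are carried as triisopropylsilyl ethers and only O3 as a tert-butyldimethylsilyl ether. This changes protecting groups only; the bond formed in step 12 and the skeletons of 16 and 18 are unaffected. "Prenyl" means 3-methylbut-2-en-1-yl throughout.

## Route

Step 1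
Reactants: 1 4-hydroxybenzaldehyde; 2 prenyl bromide
Product: 3 4-hydroxy-3-prenylbenzaldehyde
Conditions: KOH (10% aq), rt
Reagents that add atoms: none
Why: C-alkylation of an ambident phenoxide; in water the oxygen is hydrogen-bonded, and the ortho carbon (para is blocked by the formyl group) attacks the primary carbon of the allylic bromide, giving the linear prenyl group.

Step 2
Reactants: 3 4-hydroxy-3-prenylbenzaldehyde
Product: 4 4-methoxy-3-prenylbenzaldehyde
Conditions: MeI, K2CO3, acetone, reflux
Reagents that add atoms: iodomethane, CI
Why: Williamson ether synthesis on an acidic phenol; aldehyde and alkene are inert to these conditions.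

Step 3
Reactants: 4 4-methoxy-3-prenylbenzaldehyde; 5 triethyl phosphonoacetate
Product: 6 ethyl (E)-3-(4-methoxy-3-prenylphenyl)prop-2-enoate
Conditions: NaH, THF, 0 °C to rt
Reagents that add atoms: none
Why: Horner–Wadsworth–Emmons olefination; the stabilised phosphonate anion should give the E-cinnamate.

Step 4
Reactants: 6 ethyl (E)-3-(4-methoxy-3-prenylphenyl)prop-2-enoate
Product: 7 (E)-3-(4-methoxy-3-prenylphenyl)prop-2-en-1-ol
Conditions: iBu2AlH, CH2Cl2, −78 °C; aq potassium sodium tartrate
Reagents that add atoms: none
Why: 1,2-reduction of the conjugated ester by the aluminium hydride at low temperature; the alkenes are untouched and the E geometry is kept.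

Step 5
Reactants: 7 (E)-3-(4-methoxy-3-prenylphenyl)prop-2-en-1-ol
Product: 8 [(2S,3S)-3-(4-methoxy-3-prenylphenyl)oxiran-2-yl]methanol
Conditions: Ti(OiPr)4 (10 mol %), L-(+)-diisopropyl tartrate (12 mol %), tBuOOH, 4 Å MS, CH2Cl2, −20 °C; basic work-up
Reagents that add atoms: tert-butyl hydroperoxide, CC(C)(C)OO
Why: Katsuki–Sharpless asymmetric epoxidation; the allylic hydroxyl binds to the titanium tartrate complex, which passes the peroxide oxygen to one face of the adjacent alkene only, so the unbound prenyl alkene is spared. With L-(+)-tartrate an E-cinnamyl alcohol gives the (2S,3S)-epoxide; C2 of 8 becomes C3 of the target and C3 of 8 is the centre inverted in step 8. The epoxide is acid-labile because of the para methoxy group and should be used directly.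

Step 6
Reactants: 9 phloroglucinol; 2 prenyl bromide
Product: 10 2-prenylbenzene-1,3,5-triol
Conditions: DBU, THF, 0 °C to rt, 9 in excess
Reagents that add atoms: none
Why: C-alkylation of phloroglucinol through its enolate-like anion; excess 9 holds back dialkylation, and since all ring carbons are equivalent only one monoprenyl compound can form.

Step 7
Reactants: 10 2-prenylbenzene-1,3,5-triol
Product: 11 2-prenyl-3,5-bis(triisopropylsilyloxy)phenol
Conditions: iPr3SiCl (2.05 equiv), imidazole, CH2Cl2–DMF, 0 °C
Reagents that add atoms: triisopropylsilyl chloride, CC(C)[Si](Cl)(C(C)C)C(C)C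
Why: Silylation under steric control; the hydroxyl para to the prenyl group reacts first, the two ortho hydroxyls are equivalent, and once one is silylated the last is shielded by the prenyl group and the neighbouring silyl ether. The bulky silyl group is chosen because its aryl ethers resist the base of step 8 and screen C6 in step 12.

Step 8
Reactants: 8 [(2S,3S)-3-(4-methoxy-3-prenylphenyl)oxiran-2-yl]methanol; 11 2-prenyl-3,5-bis(triisopropylsilyloxy)phenol
Product: 12 (2S,3R)-3-[2-prenyl-3,5-bis(triisopropylsilyloxy)phenoxy]-3-(4-methoxy-3-prenylphenyl)propane-1,2-diol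
Conditions: Cs2CO3 (0.3 equiv), DMF, 50 °C
Reagents that add atoms: none
Why: Phenoxide opening of a 3-aryl-2,3-epoxy alcohol; the phenoxide attacks the benzylic carbon anti to the departing oxygen in an SN2 process, inverting that centre (3S in 8 to 3R in 12) and leaving C2 untouched, which gives the erythro diol. Catalytic base suffices because the product alkoxide deprotonates the next phenol, and this keeps the aryl silyl ethers away from stoichiometric base.

Step 9
Reactants: 12 (2S,3R)-3-[2-prenyl-3,5-bis(triisopropylsilyloxy)phenoxy]-3-(4-methoxy-3-prenylphenyl)propane-1,2-diol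
Product: 13 (2S,3R)-1,2-bis(tert-butyldimethylsilyloxy)-3-[2-prenyl-3,5-bis(triisopropylsilyloxy)phenoxy]-3-(4-methoxy-3-prenylphenyl)propane
Conditions: tBuMe2SiOTf, 2,6-lutidine, CH2Cl2, −78 to 0 °C
Reagents that add atoms: tert-butyldimethylsilyl trifluoromethanesulfonate, CC(C)(C)[Si](C)(C)OS(=O)(=O)C(F)(F)F
Why: Silylation of both hydroxyls with a silyl triflate and a hindered pyridine base, conditions that reach the hindered secondary hydroxyl; no stereocentre is involved.

Step 10
Reactants: 13 (2S,3R)-1,2-bis(tert-butyldimethylsilyloxy)-3-[2-prenyl-3,5-bis(triisopropylsilyloxy)phenoxy]-3-(4-methoxy-3-prenylphenyl)propane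
Product: 14 (2S,3R)-2-(tert-butyldimethylsilyloxy)-3-[2-prenyl-3,5-bis(triisopropylsilyloxy)phenoxy]-3-(4-methoxy-3-prenylphenyl)propan-1-ol
Conditions: camphorsulfonic acid (10 mol %), MeOH–CH2Cl2, 0 °C
Reagents that add atoms: none
Why: Acid-catalysed methanolysis of silyl ethers follows steric access and the basicity of the ether oxygen, so the primary alkyl ether should be cleaved well before the secondary alkyl ether and the two aryl ethers.

Step 11
Reactants: 14 (2S,3R)-2-(tert-butyldimethylsilyloxy)-3-[2-prenyl-3,5-bis(triisopropylsilyloxy)phenoxy]-3-(4-methoxy-3-prenylphenyl)propan-1-ol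
Product: 16 (2R,3R)-2-(tert-butyldimethylsilyloxy)-3-[2-prenyl-3,5-bis(triisopropylsilyloxy)phenoxy]-3-(4-methoxy-3-prenylphenyl)propanoic acid, via aldehyde 15 (not isolated)
Conditions: TEMPO (20 mol %), PhI(OAc)2, CH2Cl2–H2O, rt
Reagents that add atoms: water, O
Why: Oxoammonium-catalysed oxidation with a hypervalent iodine terminal oxidant; the primary alcohol gives the aldehyde, whose hydrate is oxidised again to the acid. The medium is weakly acidic, so the α-silyloxy aldehyde should neither epimerise nor eliminate the β-aryloxide, and alkenes and silyl ethers are not attacked.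

Step 12
Reactants: 16 (2R,3R)-2-(tert-butyldimethylsilyloxy)-3-[2-prenyl-3,5-bis(triisopropylsilyloxy)phenoxy]-3-(4-methoxy-3-prenylphenyl)propanoic acid
Product: 18 (2R,3R)-3-(tert-butyldimethylsilyloxy)-4'-methoxy-8,3'-diprenyl-5,7-bis(triisopropylsilyloxy)flavanone, via mixed anhydride 17 (not isolated)
Conditions: (CF3CO)2O, 2,6-di-tert-butylpyridine, CH2Cl2, −20 °C to rt
Reagents that add atoms: none
Why: Friedel–Crafts acylation through a carboxylic–trifluoroacetic mixed anhydride: 16 and the anhydride give 17, whose non-fluorinated acyl carbon is the electrophilic site because trifluoroacetate is the better leaving group. C4a of ring A, ortho to O1 and to the C5 silyloxy group and para to the C7 silyloxy group, attacks this carbon; a Wheland intermediate forms, trifluoroacetate leaves, and loss of the C4a proton to the pyridine base restores ring A and completes the C4–C4a bond. The closest known reaction type is the cyclisation of 3-aryloxypropanoic acids to chroman-4-ones under Friedel–Crafts conditions. Ring C closes in the 6-exo-trig mode at the acyl carbon, with the C=O bond outside the new ring. No stereocentre is created; C2 and C3 are spectators, and C3 should keep its configuration because the hindered, weakly basic pyridine cannot form a ketene from 17. The selectivity needed is regiochemical and the substrate secures it: of the two carbons ortho to O1, C8 carries the prenyl group, and C6 is out of reach of the three-atom tether and screened from external trifluoroacetylation by two triisopropylsilyl groups. Because a covalent anhydride and not a free acylium ion is the electrophile, decarbonylation of the α-oxygenated acyl group is avoided, and the buffer keeps the medium too weakly acidic to protonate the prenyl alkenes or ionise the p-methoxybenzylic C2–O1 bond.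

Step 13
Reactants: 18 (2R,3R)-3-(tert-butyldimethylsilyloxy)-4'-methoxy-8,3'-diprenyl-5,7-bis(triisopropylsilyloxy)flavanone
Product: 19 (2R,3R)-3,5,7-trihydroxy-4'-methoxy-8,3'-diprenylflavanone
Conditions: HF·pyridine, pyridine, THF, 0 °C to rt
Reagents that add atoms: none
Why: Fluoride-driven cleavage of the three Si–O bonds; the two aryl ethers are activated as leaving groups by conjugation to the C4 carbonyl. The pyridine buffer keeps the medium too weakly acidic to add to the prenyl alkenes or ionise C2–O1, and it is not basic, so C2 and C3 should not epimerise.

## Compound list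

1 | 4-hydroxybenzaldehyde | O=Cc1ccc(O)cc1 | starting material
2 | prenyl bromide (1-bromo-3-methylbut-2-ene) | CC(C)=CCBr | starting material
3 | 4-hydroxy-3-prenylbenzaldehyde | O=Cc1ccc(O)c(CC=C(C)C)c1 | intermediate
4 | 4-methoxy-3-prenylbenzaldehyde | COc1ccc(C=O)cc1CC=C(C)C | intermediate
5 | triethyl phosphonoacetate | CCOC(=O)CP(=O)(OCC)OCC | starting material
6 | ethyl (E)-3-(4-methoxy-3-prenylphenyl)prop-2-enoate | CCOC(=O)/C=C/c1ccc(OC)c(CC=C(C)C)c1 | intermediate
7 | (E)-3-(4-methoxy-3-prenylphenyl)prop-2-en-1-ol | OC/C=C/c1ccc(OC)c(CC=C(C)C)c1 | intermediate
8 | [(2S,3S)-3-(4-methoxy-3-prenylphenyl)oxiran-2-yl]methanol | OC[C@@H]1O[C@H]1c1ccc(OC)c(CC=C(C)C)c1 | intermediate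
9 | phloroglucinol (benzene-1,3,5-triol) | Oc1cc(O)cc(O)c1 | starting material
10 | 2-prenylbenzene-1,3,5-triol | CC(C)=CCc1c(O)cc(O)cc1O | intermediate
11 | 2-prenyl-3,5-bis(triisopropylsilyloxy)phenol (free hydroxyl next to the prenyl group) | CC(C)=CCc1c(O)cc(O[Si](C(C)C)(C(C)C)C(C)C)cc1O[Si](C(C)C)(C(C)C)C(C)C | intermediate
12 | (2S,3R)-3-[2-prenyl-3,5-bis(triisopropylsilyloxy)phenoxy]-3-(4-methoxy-3-prenylphenyl)propane-1,2-diol | COc1ccc([C@@H](Oc2cc(O[Si](C(C)C)(C(C)C)C(C)C)cc(O[Si](C(C)C)(C(C)C)C(C)C)c2CC=C(C)C)[C@@H](O)CO)cc1CC=C(C)C | intermediate
13 | (2S,3R)-1,2-bis(tert-butyldimethylsilyloxy)-3-[2-prenyl-3,5-bis(triisopropylsilyloxy)phenoxy]-3-(4-methoxy-3-prenylphenyl)propane | COc1ccc([C@@H](Oc2cc(O[Si](C(C)C)(C(C)C)C(C)C)cc(O[Si](C(C)C)(C(C)C)C(C)C)c2CC=C(C)C)[C@@H](O[Si](C)(C)C(C)(C)C)CO[Si](C)(C)C(C)(C)C)cc1CC=C(C)C | intermediate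
14 | (2S,3R)-2-(tert-butyldimethylsilyloxy)-3-[2-prenyl-3,5-bis(triisopropylsilyloxy)phenoxy]-3-(4-methoxy-3-prenylphenyl)propan-1-ol | COc1ccc([C@@H](Oc2cc(O[Si](C(C)C)(C(C)C)C(C)C)cc(O[Si](C(C)C)(C(C)C)C(C)C)c2CC=C(C)C)[C@@H](O[Si](C)(C)C(C)(C)C)CO)cc1CC=C(C)C | intermediate
15 | (2R,3R)-2-(tert-butyldimethylsilyloxy)-3-[2-prenyl-3,5-bis(triisopropylsilyloxy)phenoxy]-3-(4-methoxy-3-prenylphenyl)propanal (forms in the flask in step 11) | COc1ccc([C@@H](Oc2cc(O[Si](C(C)C)(C(C)C)C(C)C)cc(O[Si](C(C)C)(C(C)C)C(C)C)c2CC=C(C)C)[C@@H](O[Si](C)(C)C(C)(C)C)C=O)cc1CC=C(C)C | intermediate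
16 | (2R,3R)-2-(tert-butyldimethylsilyloxy)-3-[2-prenyl-3,5-bis(triisopropylsilyloxy)phenoxy]-3-(4-methoxy-3-prenylphenyl)propanoic acid | COc1ccc([C@@H](Oc2cc(O[Si](C(C)C)(C(C)C)C(C)C)cc(O[Si](C(C)C)(C(C)C)C(C)C)c2CC=C(C)C)[C@@H](O[Si](C)(C)C(C)(C)C)C(=O)O)cc1CC=C(C)C | intermediate
17 | mixed anhydride of 16 with trifluoroacetic acid (forms in the flask in step 12) | COc1ccc([C@@H](Oc2cc(O[Si](C(C)C)(C(C)C)C(C)C)cc(O[Si](C(C)C)(C(C)C)C(C)C)c2CC=C(C)C)[C@@H](O[Si](C)(C)C(C)(C)C)C(=O)OC(=O)C(F)(F)F)cc1CC=C(C)C | intermediate
18 | (2R,3R)-3-(tert-butyldimethylsilyloxy)-4'-methoxy-8,3'-diprenyl-5,7-bis(triisopropylsilyloxy)flavanone | COc1ccc([C@H]2Oc3c(CC=C(C)C)c(O[Si](C(C)C)(C(C)C)C(C)C)cc(O[Si](C(C)C)(C(C)C)C(C)C)c3C(=O)[C@@H]2O[Si](C)(C)C(C)(C)C)cc1CC=C(C)C | intermediate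
19 | (2R,3R)-3,5,7-trihydroxy-4'-methoxy-8,3'-diprenylflavanone | COc1ccc([C@H]2Oc3c(CC=C(C)C)c(O)cc(O)c3C(=O)[C@@H]2O)cc1CC=C(C)C | target

## Step count and least certain steps

Total: 13 steps. Longest linear sequence: 11 steps (steps 1 to 5 and 8 to 13); steps 6 and 7 form the ring A branch.

**Step 12 (key step).** The buffered mixed anhydride may be too weak an electrophile for an arene whose donors are silyloxy groups and whose reacting carbon lies next to a bulky silyl ether. The closure could then stall. If the buffer is reduced to force it, the acid released can ionise the p-methoxybenzylic C2–O1 bond or add to the prenyl alkenes, and trifluoroacetylation at C6 becomes a competing process. The fallback sets out from 16. Treatment with 1-chloro-N,N,2-trimethylprop-1-en-1-amine in CH2Cl2 at 0 °C would give, under neutral conditions, (2R,3R)-2-(tert-butyldimethylsilyloxy)-3-[2-prenyl-3,5-bis(triisopropylsilyloxy)phenoxy]-3-(4-methoxy-3-prenylphenyl)propanoyl chloride F1. This would be cyclised with Me2AlCl in CH2Cl2 at −78 °C, a Lewis acid that also consumes the hydrogen chloride formed (as methane), so no protic acid builds up. The fallback comes back to the route at 18.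

**Step 8.** Three processes may erode the step: partial ionisation of the electron-rich benzylic C–O bond, so that inversion is not clean; migration of the epoxide along the chain through the free primary alkoxide, followed by attack at the terminal carbon; and transfer of silyl groups between phenoxides under base. The fallback sets out from 8 and changes the order of events so that the ring opening is run without a free hydroxyl. Silylation (tBuMe2SiCl, imidazole, CH2Cl2) would give tert-butyl{[(2S,3S)-3-(4-methoxy-3-prenylphenyl)oxiran-2-yl]methoxy}dimethylsilane F2. This would be opened by the preformed potassium phenoxide of 11 (KN(SiMe3)2, 18-crown-6, toluene–THF, 40 °C), a medium of low polarity that disfavours ionisation, to give (2S,3R)-1-(tert-butyldimethylsilyloxy)-3-[2-prenyl-3,5-bis(triisopropylsilyloxy)phenoxy]-3-(4-methoxy-3-prenylphenyl)propan-2-ol F3. Silylation with tBuMe2SiOTf and 2,6-lutidine brings the fallback back at 13; a silyl shift between the two neighbouring oxygens in F3 would not matter, because both are silylated in 13.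

**Step 7.** Discrimination between three phenolic hydroxyls rests on sterics alone, so under- and over-silylation and silylation of both hydroxyls next to the prenyl group may leave the wanted compound as one component of a mixture. The fallback sets out from 9 and defines the free hydroxyl by construction. Double silylation of 9 (iPr3SiCl, imidazole) can give only one bis-silyl compound, 3,5-bis(triisopropylsilyloxy)phenol F4. O-alkylation with 2 (K2CO3, acetone) would give 1-(3-methylbut-2-en-1-yloxy)-3,5-bis(triisopropylsilyloxy)benzene F5. A clay-promoted 1,3-shift of the prenyl group from oxygen to the ortho carbon (montmorillonite K10 clay, CH2Cl2, 0 °C) should follow, the para carbon being blocked by its two silyloxy neighbours. The fallback comes back at 11.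

**Step 1.** O-alkylation and double C-alkylation compete with the wanted mono-C-alkylation of the phenoxide, so conversion to 3 may be low and the separation laborious. The fallback sets out from 1. Bromination ortho to the hydroxyl (Br2, CH2Cl2–MeOH, 0 °C) would give 3-bromo-4-hydroxybenzaldehyde F6, and methylation (MeI, K2CO3, acetone) 3-bromo-4-methoxybenzaldehyde F7. Stille coupling with tributyl(3-methylbut-2-en-1-yl)stannane and Pd(PPh3)4 (zerovalent palladium) in DMF at 100 °C would install the prenyl group at the carbon that carried bromine. The fallback comes back at 4 and replaces steps 1 and 2.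

## Further compounds

F1 | step 12 | (2R,3R)-2-(tert-butyldimethylsilyloxy)-3-[2-prenyl-3,5-bis(triisopropylsilyloxy)phenoxy]-3-(4-methoxy-3-prenylphenyl)propanoyl chloride | COc1ccc([C@@H](Oc2cc(O[Si](C(C)C)(C(C)C)C(C)C)cc(O[Si](C(C)C)(C(C)C)C(C)C)c2CC=C(C)C)[C@@H](O[Si](C)(C)C(C)(C)C)C(Cl)=O)cc1CC=C(C)C
F2 | step 8 | tert-butyl{[(2S,3S)-3-(4-methoxy-3-prenylphenyl)oxiran-2-yl]methoxy}dimethylsilane | CC(C)(C)[Si](C)(C)OC[C@@H]1O[C@H]1c1ccc(OC)c(CC=C(C)C)c1
F3 | step 8 | (2S,3R)-1-(tert-butyldimethylsilyloxy)-3-[2-prenyl-3,5-bis(triisopropylsilyloxy)phenoxy]-3-(4-methoxy-3-prenylphenyl)propan-2-ol | COc1ccc([C@@H](Oc2cc(O[Si](C(C)C)(C(C)C)C(C)C)cc(O[Si](C(C)C)(C(C)C)C(C)C)c2CC=C(C)C)[C@@H](O)CO[Si](C)(C)C(C)(C)C)cc1CC=C(C)C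
F4 | step 7 | 3,5-bis(triisopropylsilyloxy)phenol | Oc1cc(O[Si](C(C)C)(C(C)C)C(C)C)cc(O[Si](C(C)C)(C(C)C)C(C)C)c1
F5 | step 7 | 1-(3-methylbut-2-en-1-yloxy)-3,5-bis(triisopropylsilyloxy)benzene | CC(C)=CCOc1cc(O[Si](C(C)C)(C(C)C)C(C)C)cc(O[Si](C(C)C)(C(C)C)C(C)C)c1
F6 | step 1 | 3-bromo-4-hydroxybenzaldehyde | O=Cc1ccc(O)c(Br)c1
F7 | step 1 | 3-bromo-4-methoxybenzaldehyde | COc1ccc(C=O)cc1Br
A1 | alternative 1 | racemic 2-[3,5-bis(methoxymethoxy)-2-prenyl-6-(triethylsilylcarbonyl)phenoxy]-2-(4-methoxy-3-prenylphenyl)acetaldehyde | COc1ccc(C(C=O)Oc2c(CC=C(C)C)c(OCOC)cc(OCOC)c2C(=O)[Si](CC)(CC)CC)cc1CC=C(C)C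
A2 | alternative 1 | (2R,3R)-4'-methoxy-5,7-bis(methoxymethoxy)-8,3'-diprenyl-3-(triethylsilyloxy)flavanone | COc1ccc([C@H]2Oc3c(CC=C(C)C)c(OCOC)cc(OCOC)c3C(=O)[C@@H]2O[Si](CC)(CC)CC)cc1CC=C(C)C
A3 | alternative 2 | 3-[2-bromo-4,6-bis(methoxymethoxy)-3-prenylphenyl]-2,3-bis(tert-butyldimethylsilyloxy)-1-(4-methoxy-3-prenylphenyl)propan-1-ol, configuration as in the SMILES | COc1ccc([C@@H](O)[C@@H](O[Si](C)(C)C(C)(C)C)[C@@H](O[Si](C)(C)C(C)(C)C)c2c(Br)c(CC=C(C)C)c(OCOC)cc2OCOC)cc1CC=C(C)C
A4 | alternative 2 | (2R,3R)-2,3-trans-3,4-bis(tert-butyldimethylsilyloxy)-4'-methoxy-5,7-bis(methoxymethoxy)-8,3'-diprenylflavan, C4 as in the SMILES | COc1ccc([C@H]2Oc3c(CC=C(C)C)c(OCOC)cc(OCOC)c3[C@H](O[Si](C)(C)C(C)(C)C)[C@@H]2O[Si](C)(C)C(C)(C)C)cc1CC=C(C)C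
A5 | alternative 3 | methyl 4-[(2R,3R)-3-(tert-butyldimethylsilyloxy)-2-(4-methoxy-3-prenylphenyl)-4-oxo-3,4-dihydro-2H-pyran-6-yl]-7-methyl-3-oxooct-6-enoate | COC(=O)CC(=O)C(CC=C(C)C)C1=CC(=O)[C@H](O[Si](C)(C)C(C)(C)C)[C@@H](c2ccc(OC)c(CC=C(C)C)c2)O1
A6 | alternative 3 | (2R,3R)-3-(tert-butyldimethylsilyloxy)-5,7-dihydroxy-4'-methoxy-8,3'-diprenylflavanone | COc1ccc([C@H]2Oc3c(CC=C(C)C)c(O)cc(O)c3C(=O)[C@@H]2O[Si](C)(C)C(C)(C)C)cc1CC=C(C)C
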